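Readings and results stem from a simulated flask on assumed constants.

Start from the late end of the runs. At the last reading, 5.00 min, the summer run, charged with 0.10 M of electrophile, keeps 15.0 % of it, and the dawn run, charged with 0.17 M, keeps 15.3 %.

| flask | electrophile | nucleophile | buffer base | buffer acid | remark | time |
|---|---|---|---|---|---|---|
| summer | 0.10 M | 0.15 M | 0.225 M | 7.5 mM | run made earlier |  |
| dawn | 0.17 M | 0.15 M | 0.225 M | 7.5 mM | run made earlier |  |
| flask | 0.075 M | 0.150 M | 0.225 M | 7.50 mM |  | 6.0 min |

- summer (time / min: electrophile / %, target / %): 0.250: 93.9, 5.0; 0.667: 83.4, 11.5; 1.33: 65.0, 17.5; 2.00: 51.0, 21.8; 3.00: 33.9, 25.5; 4.00: 23.4, 27.6; 5.00: 15.0, 28.5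
- dawn (time / min: electrophile / %, target / %): 0.667: 81.2, 9.8; 1.33: 61.9, 14.6; 2.00: 47.8, 17.0; 3.00: 32.1, 19.2; 4.00: 21.6, 19.4; 5.00: 15.3, 19.6

(standard deviation of a reading: 0.3 percentage points)

- the earlier runs do not show the pH; that part of a forecast is a guess

- part of the electrophile that has reacted at 6.0 min
- pH of the solution at 6.0 min

1. Take a pseudo-first-order loss as the zero of the scale: there the percent left ignores the charge. Measure the runs from it. They part by 0.3 percentage points, and a repeated reading scatters by 0.3 points.

2. Read k from each run at its last reading. The summer run gives 0.379 min⁻¹ for k, the average loss constant up to that reading, which is ln(charged/left) divided by the time t. The dawn run gives 0.375 min⁻¹.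

3. Hold the flask against the summer run. Nucleophile, buffer base and buffer acid match; the electrophile is 0.075 M. Take that smaller charge as shifting nothing on this scale. On that assumption the flask ends further along than the summer run's last reading because it is taken 1.00 min later.

4. Reckon the flask with exp(-kt): 10.3 % left at 6.0 min, so 89.7 % reacted. The runs show no pH, so commit to none.

5. Set the forecast beside this: 89 % reacted, below my figure, and pH 7.5. Its ground: “The electrophile loss is first order and almost independent of charge”.

    electrophile + leaving group → side product B (k = 11.0 M⁻¹ min⁻¹)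
    electrophile + target → side product A (k = 3.30 M⁻¹ min⁻¹)
    buffer acid ⇌ buffer base + acid, settled at all times (K = 4.00 × 10⁻¹⁰ M)
    electrophile + nucleophile → acid + target + leaving group (k = 1.40 M⁻¹ min⁻¹)
    protonated nucleophile ⇌ nucleophile + acid, settled at all times (K = 6.30 × 10⁻⁵ M)

The flask gives 89.1 % reacted and pH 10.0. Moved from the summer run, which had reacted 84.7 % by its last reading, the charge alone gives 83.8 % and the time alone 89.7 %. Put k to use again: it reckons 10.3 % of the electrophile left, and the flask holds 10.9 %. Now scale k in proportion to the nucleophile for a neighbour flask charged with 0.060 M, all else held. That reckons 40.2 % left, and the neighbour flask holds 40.8 %.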